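The tetrahydrofuran is closed not at a C–O bond but at C3–C4 (lignan C8–C8′). Titanocene(III) opens a terminal epoxide to a C3 radical that already carries the future 3-CH2OH. Its 5-exo addition to a styrenyl allyl ether builds ring O1–C2–C3–C4–C5 and the C4 benzylic link to C6 of the dihydrobenzofuran, and sets C3 and C4 together, both relayed from the one carbinol centre C2, which a Sharpless kinetic resolution supplies. The precursor is the (S)-1-aryl-2,3-epoxypropyl ether of an (E)-cinnamyl alcohol whose arene is the finished (2S,3R)-dihydrobenzofuran, itself made by asymmetric Rh-carbenoid C–H insertion and joined by Suzuki coupling.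

Key step: step 16

Remark: the sense of induction of the chiral Rh(II) carboxylate in step 7 is assigned by analogy with simpler 2-aryl-2,3-dihydrobenzofuran-3-carboxylates; if it proves opposite, the enantiomeric catalyst is used.
Remark: ring numbering used below is oxolane O1, C2 (aryl), C3 (CH2OH), C4 (benzyl), C5; dihydrobenzofuran O1, C2 (aryl), C3 (CH2OH), C4 (OMe), C6 (side chain).

Step 1
Reactants: 1 vanillin
Product: 2 3-methoxy-4-(triisopropylsilyloxy)benzaldehyde
Conditions: TIPSCl, imidazole, DMF, rt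
Reagents that add atoms: chlorotriisopropylsilane, CC(C)[Si](Cl)(C(C)C)C(C)C
Why: Silylation of the phenol gives a bulky aryl silyl ether that should survive every later step and fall to fluoride at the end.

Step 2
Reactants: 2 3-methoxy-4-(triisopropylsilyloxy)benzaldehyde
Product: 3 [3-methoxy-4-(triisopropylsilyloxy)phenyl]methanol
Conditions: NaBH4, MeOH, 0 °C
Reagents that add atoms: none
Why: Borohydride reduction of an aryl aldehyde to the benzylic alcohol, which the aryl silyl ether should tolerate at 0 °C.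

Step 3
Reactants: 4 1,3-dimethoxybenzene; 5 dimethyl oxalate
Product: 7 methyl 2-(2,6-dimethoxyphenyl)-2-oxoacetate, via 2,6-dimethoxyphenyllithium 6 (not isolated)
Conditions: n-BuLi, THF, 0 °C to rt; then cannulated into (CO2Me)2 (3 equiv), THF, −78 °C; aq. NH4Cl
Reagents that add atoms: none
Why: Directed ortho-metalation occurs at the carbon flanked by both methoxy groups, and inverse addition of the hindered aryllithium to excess oxalate should stop at the keto ester (acyl substitution).

Step 4
Reactants: 7 methyl 2-(2,6-dimethoxyphenyl)-2-oxoacetate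
Product: 8 methyl 2-(2-hydroxy-6-methoxyphenyl)-2-oxoacetate
Conditions: BCl3 (1.1 equiv), CH2Cl2, −78 to 0 °C; then H2O
Reagents that add atoms: none
Why: Chelation-assisted ether cleavage: BCl3 bound between the ketone oxygen and one ortho methoxy group should remove a single methyl group, since the resulting aryloxyboron chelate deactivates the second one and the ester is inert at this temperature.

Step 5
Reactants: 8 methyl 2-(2-hydroxy-6-methoxyphenyl)-2-oxoacetate; 3 [3-methoxy-4-(triisopropylsilyloxy)phenyl]methanol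
Product: 9 methyl 2-[2-methoxy-6-[[3-methoxy-4-(triisopropylsilyloxy)phenyl]methoxy]phenyl]-2-oxoacetate
Conditions: PPh3, DIAD, THF, 0 °C to rt
Reagents that add atoms: none
Why: Mitsunobu etherification of a phenol made acidic by its ortho acyl group with a primary benzylic alcohol, under neutral conditions that spare the keto ester and the silyl ether.

Step 6
Reactants: 9 methyl 2-[2-methoxy-6-[[3-methoxy-4-(triisopropylsilyloxy)phenyl]methoxy]phenyl]-2-oxoacetate
Product: 11 methyl 2-diazo-2-[2-methoxy-6-[[3-methoxy-4-(triisopropylsilyloxy)phenyl]methoxy]phenyl]acetate, via tosylhydrazone 10 (not isolated)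
Conditions: TsNHNH2, AcOH (cat.), MeOH, 60 °C; then DBU, CH2Cl2, rt
Reagents that add atoms: 4-methylbenzenesulfonohydrazide, Cc1ccc(cc1)S(=O)(=O)NN
Why: Condensation of the electrophilic α-keto ester with tosylhydrazide followed by base-induced loss of sulfinate (Bamford–Stevens reaction) should give the aryl diazoacetate without needing the arylacetic ester.

Step 7
Reactants: 11 methyl 2-diazo-2-[2-methoxy-6-[[3-methoxy-4-(triisopropylsilyloxy)phenyl]methoxy]phenyl]acetate
Product: 13 methyl (2S,3S)-4-methoxy-2-[3-methoxy-4-(triisopropylsilyloxy)phenyl]-2,3-dihydro-1-benzofuran-3-carboxylate (trans ester), via cis ester 12 (not isolated)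
Conditions: Rh2(R-PTTL)4 (1 mol %), toluene, −60 °C; then DBU, 40 °C
Reagents that add atoms: none
Why: Rh(II)-carbenoid intramolecular 1,5 C–H insertion into the benzylic ether methylene, which is activated by oxygen and the electron-rich aryl group and should therefore win over the primary C–H of the flanking methoxy group; the chiral carboxylate selects one enantiotopic hydrogen and so sets C2 (S), and DBU then epimerises the kinetic cis ester at C3 to the more stable trans ester.

Step 8
Reactants: 13 methyl (2S,3S)-4-methoxy-2-[3-methoxy-4-(triisopropylsilyloxy)phenyl]-2,3-dihydro-1-benzofuran-3-carboxylate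
Product: 14 [(2S,3R)-4-methoxy-2-[3-methoxy-4-(triisopropylsilyloxy)phenyl]-2,3-dihydro-1-benzofuran-3-yl]methanol
Conditions: DIBAL-H, CH2Cl2, −78 to 0 °C; Rochelle salt
Reagents that add atoms: none
Why: Hydride reduction of the ester to the primary alcohol at low temperature should leave the trans C2/C3 relationship and the aryl silyl ether intact (the descriptor at C3 changes only through CIP priorities).

Step 9
Reactants: 14 [(2S,3R)-4-methoxy-2-[3-methoxy-4-(triisopropylsilyloxy)phenyl]-2,3-dihydro-1-benzofuran-3-yl]methanol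
Product: 16 [(2S,3R)-4-methoxy-2-[3-methoxy-4-(triisopropylsilyloxy)phenyl]-6-(4,4,5,5-tetramethyl-1,3,2-dioxaborolan-2-yl)-2,3-dihydro-1-benzofuran-3-yl]methanol, via O-borylated boronate 15 (not isolated)
Conditions: [Ir(cod)OMe]2 (1.5 mol %), dtbpy (3 mol %), B2pin2 (1.5 equiv), THF, 70 °C; then MeOH, rt
Reagents that add atoms: bis(pinacolato)diboron, CC1(C)OB(OC1(C)C)B1OC(C)(C)C(C)(C)O1
Why: Iridium-catalysed aromatic C–H borylation is sterically governed, and C6–H is the only aryl hydrogen of 14 with no ortho substituent, so boron should enter para to C3a; the hydroxyl is borylated in passing and freed again by methanol.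

Step 10
Reactants: 17 isovanillin
Product: 18 4-methoxy-3-(triisopropylsilyloxy)benzaldehyde
Conditions: TIPSCl, imidazole, DMF, rt
Reagents that add atoms: chlorotriisopropylsilane, CC(C)[Si](Cl)(C(C)C)C(C)C
Why: Silylation of the phenol, as in step 1, so that both phenols can be released together in the last step.

Step 11
Reactants: 18 4-methoxy-3-(triisopropylsilyloxy)benzaldehyde; 19 vinylmagnesium bromide
Product: 20 rac-1-[4-methoxy-3-(triisopropylsilyloxy)phenyl]prop-2-en-1-ol
Conditions: THF, −78 to 0 °C; aq. NH4Cl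
Reagents that add atoms: none
Why: Grignard 1,2-addition to the aldehyde gives the racemic secondary allylic alcohol needed for the resolution.

Step 12
Reactants: 20 rac-1-[4-methoxy-3-(triisopropylsilyloxy)phenyl]prop-2-en-1-ol
Product: 21 (S)-[4-methoxy-3-(triisopropylsilyloxy)phenyl][(2R)-oxiran-2-yl]methanol
Conditions: Ti(OiPr)4 (0.2 equiv), L-(+)-DIPT (0.24 equiv), t-BuOOH (0.45 equiv), 4 Å MS, CH2Cl2, −20 °C, stopped near 45% conversion
Reagents that add atoms: tert-butyl hydroperoxide, CC(C)(C)OO
Why: Sharpless kinetic resolution: with L-(+)-DIPT the (R)-enantiomer of 20 should be epoxidised much faster and to the erythro product, giving the (1S)-carbinol 21 (descriptor changed only by CIP priorities) and leaving (S)-20, which is separated; only the carbinol centre matters later.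

Step 13
Reactants: 21 (S)-[4-methoxy-3-(triisopropylsilyloxy)phenyl][(2R)-oxiran-2-yl]methanol; 22 propargyl bromide
Product: 23 (2R)-2-[(S)-[4-methoxy-3-(triisopropylsilyloxy)phenyl](prop-2-yn-1-yloxy)methyl]oxirane
Conditions: NaH, Bu4NI (cat.), THF/DMF, −20 to 0 °C, bromide present before the base
Reagents that add atoms: none
Why: Williamson etherification in an aprotic medium with the reactive bromide already present should trap the alkoxide faster than it can undergo epoxide migration, and leaves the carbinol centre untouched.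

Step 14
Reactants: 23 (2R)-2-[(S)-[4-methoxy-3-(triisopropylsilyloxy)phenyl](prop-2-yn-1-yloxy)methyl]oxirane
Product: 25 (2R)-2-[(S)-[[(2E)-3-iodoprop-2-en-1-yl]oxy][4-methoxy-3-(triisopropylsilyloxy)phenyl]methyl]oxirane, via alkenylzirconocene 24 (not isolated)
Conditions: Cp2Zr(H)Cl (1.3 equiv), THF, rt; then I2, 0 °C
Reagents that add atoms: iodine, II
Why: Hydrozirconation of the terminal alkyne with the Schwartz reagent is syn and places zirconium at the terminus, and iodinolysis with retention should give the E-vinyl iodide, the alkyne reacting well before the oxirane.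

Step 15
Reactants: 16 [(2S,3R)-4-methoxy-2-[3-methoxy-4-(triisopropylsilyloxy)phenyl]-6-(4,4,5,5-tetramethyl-1,3,2-dioxaborolan-2-yl)-2,3-dihydro-1-benzofuran-3-yl]methanol; 25 (2R)-2-[(S)-[[(2E)-3-iodoprop-2-en-1-yl]oxy][4-methoxy-3-(triisopropylsilyloxy)phenyl]methyl]oxirane
Product: 26 [(2S,3R)-4-methoxy-6-[(1E)-3-[(S)-[4-methoxy-3-(triisopropylsilyloxy)phenyl][(2R)-oxiran-2-yl]methoxy]prop-1-en-1-yl]-2-[3-methoxy-4-(triisopropylsilyloxy)phenyl]-2,3-dihydro-1-benzofuran-3-yl]methanol
Conditions: Pd(dppf)Cl2 (5 mol %), K3PO4, THF/H2O, 40 °C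
Reagents that add atoms: none
Why: Suzuki–Miyaura coupling of an aryl boronate with a vinyl iodide proceeds with retention of the E geometry under conditions mild enough that the terminal oxirane, the free hydroxyl and the silyl ethers should survive.

Step 16
Reactants: 26 [(2S,3R)-4-methoxy-6-[(1E)-3-[(S)-[4-methoxy-3-(triisopropylsilyloxy)phenyl][(2R)-oxiran-2-yl]methoxy]prop-1-en-1-yl]-2-[3-methoxy-4-(triisopropylsilyloxy)phenyl]-2,3-dihydro-1-benzofuran-3-yl]methanol
Product: 27 [(2S,3R)-6-[[(3S,4S,5R)-4-(hydroxymethyl)-5-[4-methoxy-3-(triisopropylsilyloxy)phenyl]oxolan-3-yl]methyl]-4-methoxy-2-[3-methoxy-4-(triisopropylsilyloxy)phenyl]-2,3-dihydro-1-benzofuran-3-yl]methanol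
Conditions: Cp2TiCl2 (3 equiv), Zn dust, THF, rt, the green Cp2TiCl solution added slowly to 26 (0.01 M); then 1 M aq. HCl, 0 °C
Reagents that add atoms: none
Why: Titanocene(III)-mediated reductive epoxide opening with 5-exo radical cyclisation (Nugent–RajanBabu type, the reaction class established for epoxy allyl ethers): Cp2TiCl transfers one electron to the oxirane, which opens at the more substituted C–O bond to the secondary C3 radical bearing CH2OTi. This radical adds 5-exo-trig to the proximal carbon of the E-styrenyl double bond, closing ring O1–C2–C3–C4–C5 through the C3–C4 bond, and the benzylic radical so formed is reduced by a second Cp2TiCl and protonated, or takes hydrogen from THF, to give the ArCH2 group. C2 is the only controlling element: in the chair-like Beckwith–Houk transition state its aryl group is pseudo-equatorial, the CH2OTi group on the planar radical carbon turns anti to it (2,3-trans) and the styryl carbon adds cis to that CH2OTi group (3,4-cis, 2,4-trans), so the C3 and C4 configurations of the target should both follow from C2. The former oxirane stereocentre becomes the radical and is erased, so only the carbinol configuration of 26 has to be pure. The step needs cyclisation to outrun reduction of the first radical to an organotitanium that would eliminate to an alkene; the fast 5-exo addition to a styrene and the slow addition of Ti(III) at high dilution should secure this, and the silyl ethers, the free hydroxyl and both benzylic ethers are inert to Cp2TiCl.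

Step 17
Reactants: 27 [(2S,3R)-6-[[(3S,4S,5R)-4-(hydroxymethyl)-5-[4-methoxy-3-(triisopropylsilyloxy)phenyl]oxolan-3-yl]methyl]-4-methoxy-2-[3-methoxy-4-(triisopropylsilyloxy)phenyl]-2,3-dihydro-1-benzofuran-3-yl]methanol
Product: 28 5-[(2R,3S,4S)-4-[[(2S,3R)-2-(4-hydroxy-3-methoxyphenyl)-3-(hydroxymethyl)-4-methoxy-2,3-dihydro-1-benzofuran-6-yl]methyl]-3-(hydroxymethyl)oxolan-2-yl]-2-methoxyphenol (CNP0242386.1)
Conditions: TBAF, AcOH, THF, 0 °C; aq. NH4Cl
Reagents that add atoms: none
Why: Buffered fluoride desilylation should free both phenols without acid or hydrogenolysis, so the two benzylic ring C–O bonds and all five stereocentres are not put at risk.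

Compound list
1 | vanillin (4-hydroxy-3-methoxybenzaldehyde) | COc1cc(C=O)ccc1O | starting material
2 | 3-methoxy-4-(triisopropylsilyloxy)benzaldehyde | COc1cc(C=O)ccc1O[Si](C(C)C)(C(C)C)C(C)C | intermediate
3 | [3-methoxy-4-(triisopropylsilyloxy)phenyl]methanol | COc1cc(CO)ccc1O[Si](C(C)C)(C(C)C)C(C)C | intermediate
4 | 1,3-dimethoxybenzene | COc1cccc(OC)c1 | starting material
5 | dimethyl oxalate | COC(=O)C(=O)OC | starting material
6 | 2,6-dimethoxyphenyllithium | [Li]c1c(OC)cccc1OC | intermediate (not isolated)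
7 | methyl 2-(2,6-dimethoxyphenyl)-2-oxoacetate | COC(=O)C(=O)c1c(OC)cccc1OC | intermediate
8 | methyl 2-(2-hydroxy-6-methoxyphenyl)-2-oxoacetate | COC(=O)C(=O)c1c(O)cccc1OC | intermediate
9 | methyl 2-[2-methoxy-6-[[3-methoxy-4-(triisopropylsilyloxy)phenyl]methoxy]phenyl]-2-oxoacetate | COC(=O)C(=O)c1c(OC)cccc1OCc1ccc(O[Si](C(C)C)(C(C)C)C(C)C)c(OC)c1 | intermediate
10 | N-tosylhydrazone of 9 | COC(=O)C(=NNS(=O)(=O)c1ccc(C)cc1)c1c(OC)cccc1OCc1ccc(O[Si](C(C)C)(C(C)C)C(C)C)c(OC)c1 | intermediate (not isolated)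
11 | methyl 2-diazo-2-[2-methoxy-6-[[3-methoxy-4-(triisopropylsilyloxy)phenyl]methoxy]phenyl]acetate | COC(=O)C(=[N+]=[N-])c1c(OC)cccc1OCc1ccc(O[Si](C(C)C)(C(C)C)C(C)C)c(OC)c1 | intermediate
12 | methyl (2S,3R)-4-methoxy-2-[3-methoxy-4-(triisopropylsilyloxy)phenyl]-2,3-dihydro-1-benzofuran-3-carboxylate (cis) | COc1cccc2O[C@H](c3ccc(O[Si](C(C)C)(C(C)C)C(C)C)c(OC)c3)[C@H](C(=O)OC)c12 | intermediate (not isolated)
13 | methyl (2S,3S)-4-methoxy-2-[3-methoxy-4-(triisopropylsilyloxy)phenyl]-2,3-dihydro-1-benzofuran-3-carboxylate (trans) | COc1cccc2O[C@H](c3ccc(O[Si](C(C)C)(C(C)C)C(C)C)c(OC)c3)[C@@H](C(=O)OC)c12 | intermediate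
14 | [(2S,3R)-4-methoxy-2-[3-methoxy-4-(triisopropylsilyloxy)phenyl]-2,3-dihydro-1-benzofuran-3-yl]methanol (trans) | COc1cccc2O[C@H](c3ccc(O[Si](C(C)C)(C(C)C)C(C)C)c(OC)c3)[C@@H](CO)c12 | intermediate
15 | 6-(pinacolboryl) derivative of 14 with the hydroxyl as its O-pinacolboryl ether | COc1cc(B3OC(C)(C)C(C)(C)O3)cc2O[C@H](c3ccc(O[Si](C(C)C)(C(C)C)C(C)C)c(OC)c3)[C@@H](COB3OC(C)(C)C(C)(C)O3)c12 | intermediate (not isolated)
16 | [(2S,3R)-4-methoxy-2-[3-methoxy-4-(triisopropylsilyloxy)phenyl]-6-(4,4,5,5-tetramethyl-1,3,2-dioxaborolan-2-yl)-2,3-dihydro-1-benzofuran-3-yl]methanol | COc1cc(B3OC(C)(C)C(C)(C)O3)cc2O[C@H](c3ccc(O[Si](C(C)C)(C(C)C)C(C)C)c(OC)c3)[C@@H](CO)c12 | intermediate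
17 | isovanillin (3-hydroxy-4-methoxybenzaldehyde) | COc1ccc(C=O)cc1O | starting material
18 | 4-methoxy-3-(triisopropylsilyloxy)benzaldehyde | COc1ccc(C=O)cc1O[Si](C(C)C)(C(C)C)C(C)C | intermediate
19 | vinylmagnesium bromide | C=C[Mg]Br | starting material
20 | rac-1-[4-methoxy-3-(triisopropylsilyloxy)phenyl]prop-2-en-1-ol | COc1ccc(C(O)C=C)cc1O[Si](C(C)C)(C(C)C)C(C)C | intermediate
21 | (S)-[4-methoxy-3-(triisopropylsilyloxy)phenyl][(2R)-oxiran-2-yl]methanol | COc1ccc([C@H](O)[C@H]2CO2)cc1O[Si](C(C)C)(C(C)C)C(C)C | intermediate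
22 | propargyl bromide (3-bromoprop-1-yne) | C#CCBr | starting material
23 | (2R)-2-[(S)-[4-methoxy-3-(triisopropylsilyloxy)phenyl](prop-2-yn-1-yloxy)methyl]oxirane | COc1ccc([C@H](OCC#C)[C@H]2CO2)cc1O[Si](C(C)C)(C(C)C)C(C)C | intermediate
24 | (E)-alkenylzirconocene chloride from 23 (Zr at the alkene terminus) | COc1ccc([C@H](OC/C=C/[Zr](Cl)(C2C=CC=C2)C2C=CC=C2)[C@H]2CO2)cc1O[Si](C(C)C)(C(C)C)C(C)C | intermediate (not isolated)
25 | (2R)-2-[(S)-[[(2E)-3-iodoprop-2-en-1-yl]oxy][4-methoxy-3-(triisopropylsilyloxy)phenyl]methyl]oxirane | COc1ccc([C@H](OC/C=C/I)[C@H]2CO2)cc1O[Si](C(C)C)(C(C)C)C(C)C | intermediate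
26 | [(2S,3R)-4-methoxy-6-[(1E)-3-[(S)-[4-methoxy-3-(triisopropylsilyloxy)phenyl][(2R)-oxiran-2-yl]methoxy]prop-1-en-1-yl]-2-[3-methoxy-4-(triisopropylsilyloxy)phenyl]-2,3-dihydro-1-benzofuran-3-yl]methanol | COc1ccc([C@H](OC/C=C/c3cc(OC)c4c(c3)O[C@H](c3ccc(O[Si](C(C)C)(C(C)C)C(C)C)c(OC)c3)[C@H]4CO)[C@H]2CO2)cc1O[Si](C(C)C)(C(C)C)C(C)C | intermediate
27 | bis(triisopropylsilyl) ether of the target: (2R,3S,4S)-oxolane and (2S,3R)-dihydrobenzofuran | COc1ccc([C@@H]2OC[C@@H](Cc3cc(OC)c4c(c3)O[C@H](c3ccc(O[Si](C(C)C)(C(C)C)C(C)C)c(OC)c3)[C@H]4CO)[C@H]2CO)cc1O[Si](C(C)C)(C(C)C)C(C)C | intermediate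
28 | 5-[(2R,3S,4S)-4-[[(2S,3R)-2-(4-hydroxy-3-methoxyphenyl)-3-(hydroxymethyl)-4-methoxy-2,3-dihydro-1-benzofuran-6-yl]methyl]-3-(hydroxymethyl)oxolan-2-yl]-2-methoxyphenol | COc1ccc([C@@H]2OC[C@@H](Cc3cc(OC)c4c(c3)O[C@H](c3ccc(O)c(OC)c3)[C@H]4CO)[C@H]2CO)cc1O | target

Total step count: 17. Longest linear sequence: 10 steps (3, 4, 5, 6, 7, 8, 9, 15, 16, 17, from 1,3-dimethoxybenzene).

Steps most likely to fail

Step 16 (key step). The 5-exo closure may show poor facial selectivity at C4, so that the 3,4-trans isomer accompanies the wanted 3,4-cis product. The fallback sets C4 by hydroboration instead of in the radical closure. It sets out from 23 and 16 and comes back at 27. The titanocene(III) conditions of step 16 are applied to the propargyl ether 23, whose 5-exo-dig closure creates only C3 (trans to the aryl group) and should give [(2R,3S)-2-[4-methoxy-3-(triisopropylsilyloxy)phenyl]-4-methylideneoxolan-3-yl]methanol F1. Boronate 16 is converted with CuBr2 in aqueous methanol into the 6-bromo-dihydrobenzofuran alcohol F2. Hydroboration of F1 with 9-BBN-H (one extra equivalent for the hydroxyl) should deliver hydrogen to C4 from the face anti to the adjacent C3 substituent, giving the B-alkyl borane F3 with the boron-bearing carbon cis to C3–CH2O. F3 is coupled in the same flask with F2 (Pd(dppf)Cl2, aq. K3PO4, THF/DMF, B-alkyl Suzuki–Miyaura coupling) to give 27.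

Step 7. The carbenoid carries two ortho substituents and is twisted out of conjugation, so the chiral catalyst may discriminate the two benzylic hydrogens poorly and the enantiomeric purity at C2 may be insufficient. The fallback replaces asymmetric catalysis by resolution. It sets out from 11 and comes back at 14. Rh2(OAc)4 followed by DBU gives the racemic trans ester, that is 13 together with its enantiomer, the (2R,3R)-ester F4. DIBAL-H reduction gives 14 together with the (2R,3S)-alcohol F5. Esterification with (S)-O-methylmandelic acid (DCC, DMAP) gives the diastereomeric esters F6 (from 14) and F7 (from F5), which are separated by chromatography. DIBAL-H cleavage of F6 returns 14.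

Step 13. The alkoxide of 21 may undergo epoxide migration (Payne rearrangement) to the conjugated 3-aryl-oxiranylmethoxide before it is alkylated, giving the wrong ether. The fallback forms the ether before any oxirane exists. It sets out from 20 and comes back at 23. Sharpless kinetic resolution of 20 with D-(−)-DIPT, run past 55% conversion, consumes the (S)-enantiomer as the epoxy alcohol F9 and leaves (R)-1-[4-methoxy-3-(triisopropylsilyloxy)phenyl]prop-2-en-1-ol F8. F8 is propargylated (NaH, 22, THF) to the ether F10. Buffered mCPBA then epoxidises the vinyl group (the alkyne should be inert) to give 23 together with its oxirane epimer F11. The two are separated; F11 is equally usable, since step 16 erases the oxirane centre.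

Further compounds
F1 | step 16 | [(2R,3S)-2-[4-methoxy-3-(triisopropylsilyloxy)phenyl]-4-methylideneoxolan-3-yl]methanol | COc1ccc([C@@H]2OCC(=C)[C@H]2CO)cc1O[Si](C(C)C)(C(C)C)C(C)C
F2 | step 16 | [(2S,3R)-6-bromo-4-methoxy-2-[3-methoxy-4-(triisopropylsilyloxy)phenyl]-2,3-dihydro-1-benzofuran-3-yl]methanol | COc1cc(Br)cc2O[C@H](c3ccc(O[Si](C(C)C)(C(C)C)C(C)C)c(OC)c3)[C@@H](CO)c12
F3 | step 16 | B-alkyl-9-BBN adduct of F1 (2R,3S,4S; hydroxyl as its 9-BBN borinate) | COc1ccc([C@@H]2OC[C@@H](CB3C4CCCC3CCC4)[C@H]2COB2C3CCCC2CCC3)cc1O[Si](C(C)C)(C(C)C)C(C)C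
F4 | step 7 | methyl (2R,3R)-4-methoxy-2-[3-methoxy-4-(triisopropylsilyloxy)phenyl]-2,3-dihydro-1-benzofuran-3-carboxylate | COc1cccc2O[C@@H](c3ccc(O[Si](C(C)C)(C(C)C)C(C)C)c(OC)c3)[C@H](C(=O)OC)c12
F5 | step 7 | [(2R,3S)-4-methoxy-2-[3-methoxy-4-(triisopropylsilyloxy)phenyl]-2,3-dihydro-1-benzofuran-3-yl]methanol | COc1cccc2O[C@@H](c3ccc(O[Si](C(C)C)(C(C)C)C(C)C)c(OC)c3)[C@H](CO)c12
F6 | step 7 | (2S)-2-methoxy-2-phenylacetate of 14 | COc1cccc2O[C@H](c3ccc(O[Si](C(C)C)(C(C)C)C(C)C)c(OC)c3)[C@@H](COC(=O)[C@@H](OC)c3ccccc3)c12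
F7 | step 7 | (2S)-2-methoxy-2-phenylacetate of F5 | COc1cccc2O[C@@H](c3ccc(O[Si](C(C)C)(C(C)C)C(C)C)c(OC)c3)[C@H](COC(=O)[C@@H](OC)c3ccccc3)c12
F8 | step 13 | (R)-1-[4-methoxy-3-(triisopropylsilyloxy)phenyl]prop-2-en-1-ol | COc1ccc([C@H](O)C=C)cc1O[Si](C(C)C)(C(C)C)C(C)C
F9 | step 13 | (R)-[4-methoxy-3-(triisopropylsilyloxy)phenyl][(2S)-oxiran-2-yl]methanol | COc1ccc([C@@H](O)[C@@H]2CO2)cc1O[Si](C(C)C)(C(C)C)C(C)C
F10 | step 13 | triisopropyl[2-methoxy-5-[(1R)-1-(prop-2-yn-1-yloxy)prop-2-en-1-yl]phenoxy]silane | COc1ccc([C@H](OCC#C)C=C)cc1O[Si](C(C)C)(C(C)C)C(C)C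
F11 | step 13 | (2S)-2-[(S)-[4-methoxy-3-(triisopropylsilyloxy)phenyl](prop-2-yn-1-yloxy)methyl]oxirane | COc1ccc([C@H](OCC#C)[C@@H]2CO2)cc1O[Si](C(C)C)(C(C)C)C(C)C
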